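Start from what the green run left unaccounted for. At 120 s it held 59% of the charge as target and 3% as substrate, so a gap of 38.0% stood in neither, against 17.0% at 60.0 s. Target is therefore an intermediate, and the choice below is between two stopping points on its falling side.

| flask | substrate | enzyme | remark | time |
|---|---|---|---|---|
| green | 0.097 M | 10 µM | run made earlier |  |
| teal | 0.15 M | 10 µM | run made earlier |  |
| red | 0.23 M | 10 µM | run made earlier |  |
| grey | 0.10 M | 8.9 µM | run made earlier |  |
| Sunday's | 0.20 M | 6.0 µM |  | 2.0 min |
| Saturday's | 0.10 M | 10 µM |  | 2.0 min |

| run | time / s | target / % | substrate / % |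
|---|---|---|---|
| green | 10.0 | 29 | 66 |
| green | 20.0 | 52 | 48 |
| green | 30.0 | 63 | 28 |
| green | 60.0 | 75 | 8 |
| green | 120 | 59 | 3 |
| teal | 10.0 | 29 | 68 |
| teal | 30.0 | 58 | 30 |
| teal | 60.0 | 69 | 10 |
| teal | 80.0 | 67 | 1 |
| teal | 120 | 56 | 0 |
| red | 25.0 | 57 | 42 |
| red | 50.0 | 70 | 17 |
| red | 80.0 | 66 | 6 |
| red | 90.0 | 63 | 2 |
| red | 120 | 62 | 0 |
| grey | 25.0 | 52 | 43 |
| grey | 50.0 | 68 | 15 |
| grey | 80.0 | 68 | 3 |
| grey | 90.0 | 64 | 5 |
| grey | 120 | 63 | 0 |

(scatter of a reading: 2 percentage points)

- the analysis behind the earlier runs scatters by 2 percentage points, standard deviation

* the flask that ends with the higher amount of target, in percent of the substrate charged, or "neither" when 2 percentage points or less lies between them (Sunday's / Saturday's / neither)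
* final target, as a percentage of the substrate charged, in Sunday's
* final target, as a percentage of the substrate charged, in Saturday's

Treat target as the charge minus a small substrate remainder and the gap, and reckon only those two corrections. First leave the substrate charge aside: at 120 s the green, teal and red runs read 59%, 56% and 62%, which is no steady trend with the charge, since teal, with the middle charge, reads less than the other two.

Next, put every flask on the enzyme clock, the running time multiplied by the flask's enzyme and divided by 10 µM. Sunday's stops at 72.0 s and Saturday's at 120 s, so Sunday's stops earlier on this clock.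

This clock is my own wager. Test it on grey's last reading, which stands at 107 s: target reads 63% against green's 59%, the direction the clock asks, but the step is small beside the scatter.

Now read the answer. Grey at 80.0 s stands at 71.2 s on the clock and shows 68% target, so expect that for Sunday's. Green's last reading stands in for Saturday's at 59%. The lead of 9 percentage points exceeds the margin of 2 points, so charge Sunday's.

The forecast also says Sunday's, with 68% for Sunday's and 59% for Saturday's, and warns: “The runs barely separate these cases, since enzyme varied little”.

The simulation gives Sunday's, with 68.8% for Sunday's and 58.2% for Saturday's, as forecast.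

    target + enzyme ⇌ isomer of the product + enzyme, rate k1*[enzyme]*[target] forward; the back reaction follows from the equilibrium constant (K = 1.50, k = 760 M⁻¹ s⁻¹)
    substrate + enzyme → target + enzyme, rate k2*[substrate]*[enzyme]/(1 + ([substrate]/Km2)) (0.476 M, k = 4530 M⁻¹ s⁻¹)

In Saturday's, the substrate-to-target step passed the midpoint of its turnover by 0.292 min, and at 0.292 min target was made 6.14 times faster than it was used up, net. The target-to-isomer step reached its midpoint by 0.964 min, and at 2.00 min, with 0.54% substrate left, making ran at 0.105 of the net using up. Sunday's stopped at 72.0 s on the clock with 25.5% isomer of the product. The flask like Saturday's with 1.7 × 10⁻⁵ M enzyme stood at 204 s on the clock when it ended with 46.5% target.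

Readings and results were computed with constants of no real substance; scatter was added.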